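The cyclopentane of the cyclol core (tertiary ether carbon, its two CH2 groups and the two ring-fusion CH carbons) is traced back to a cyclopropane. A triplet-sensitised vinylcyclopropane 1,3-shift of a 4-silyloxy-2,5,5-trimethylbicyclo[4.1.0]hept-2-ene grows that three-membered ring by two atoms into the cyclopentene while the six-membered ring shrinks to the gem-dimethylcyclobutane, exploiting the shared ring-fusion bond of the bicyclo[3.2.0]heptane. One carbinol centre, set by asymmetric borylation, survives the diradical and relays absolute configuration. The derived cyclobutanone is condensed with a dibenzoxepinone; exo conjugate reduction and capture of the tertiary cation by the carbonyl oxygen then close the dihydropyran.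

Key step: step 6

Remark on the chemistry: dienone 1 is taken as a catalogue compound, and 5 to 8 are drawn as the anti cyclopropane diastereomer although the syn isomer is carried along, because both give the same diradical in step 6.

Step 1
Reactants: 1 4,4-dimethylcyclohexa-2,5-dien-1-one
Product: 3 (S)-5-hydroxy-4,4-dimethylcyclohex-2-en-1-one, via pinacol boronate 2 (not isolated)
Conditions: CuCl (5 mol%), NaOtBu (10 mol%), QuinoxP* (enantiomer that gives the S centre, 6 mol%), B2pin2 (1.0 equiv), MeOH, THF, 0 °C; then H2O2, pH 7 phosphate buffer, 0 °C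
Reagents that add atoms: bis(pinacolato)diboron CC1(C)OB(OC1(C)C)B1OC(C)(C)C(C)(C)O1 (boron of 2); hydrogen peroxide OO (hydroxyl oxygen of 3)
Why: Desymmetrising copper-catalysed asymmetric conjugate borylation of one of the two homotopic enone units, in which the ligand-controlled face of boron delivery sets C-5, followed by stereoretentive oxidation of the C–B bond.

Step 2
Reactants: 3 (S)-5-hydroxy-4,4-dimethylcyclohex-2-en-1-one
Product: 4 (S)-5-[(tert-butyldimethylsilyl)oxy]-4,4-dimethylcyclohex-2-en-1-one
Conditions: TBSCl, imidazole, DMF, 0 °C to rt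
Reagents that add atoms: tert-butyldimethylsilyl chloride CC(C)(C)[Si](C)(C)Cl
Why: Silylation of the secondary alcohol under non-enolising conditions gives the bulky group that later steers the ring closure; no stereocentre is touched.

Step 3
Reactants: 4 (S)-5-[(tert-butyldimethylsilyl)oxy]-4,4-dimethylcyclohex-2-en-1-one
Product: 5 (1R,4S,6S)-4-[(tert-butyldimethylsilyl)oxy]-5,5-dimethylbicyclo[4.1.0]heptan-2-one
Conditions: Me3S(O)I, NaH, DMSO, rt
Reagents that add atoms: trimethylsulfoxonium iodide C[S+](C)(C)=O.[I-]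
Why: Corey–Chaykovsky cyclopropanation of the enone, with the ylide expected to add mainly anti to the silyloxy group and 3-exo closure giving the cis ring fusion; the cyclopropane configuration is of no consequence later.

Step 4
Reactants: 5 (1R,4S,6S)-4-[(tert-butyldimethylsilyl)oxy]-5,5-dimethylbicyclo[4.1.0]heptan-2-one
Product: 7 (1R,4S,6S)-4-[(tert-butyldimethylsilyl)oxy]-5,5-dimethylbicyclo[4.1.0]hept-2-en-2-yl trifluoromethanesulfonate, via lithium enolate 6 (not isolated)
Conditions: LiN(SiMe3)2, THF, −78 °C; Comins' reagent, −78 °C; aq. NH4Cl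
Reagents that add atoms: lithium bis(trimethylsilyl)amide [Li]N([Si](C)(C)C)[Si](C)(C)C (lithium of 6); Comins' reagent O=S(=O)(N(c1ccc(Cl)cn1)S(=O)(=O)C(F)(F)F)C(F)(F)F
Why: Kinetic deprotonation at the CH2 group rather than the cyclopropyl CH and O-triflation at low temperature, where the β-silyloxy enolate should not eliminate; no stereocentre changes.

Step 5
Reactants: 7 (1R,4S,6S)-4-[(tert-butyldimethylsilyl)oxy]-5,5-dimethylbicyclo[4.1.0]hept-2-en-2-yl trifluoromethanesulfonate
Product: 8 tert-butyldimethyl{[(1R,4S,6S)-2,5,5-trimethylbicyclo[4.1.0]hept-2-en-4-yl]oxy}silane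
Conditions: MeMgBr, Fe(acac)3 (5 mol%), THF–NMP, −30 °C
Reagents that add atoms: methylmagnesium bromide C[Mg]Br
Why: Iron-catalysed Kumada-type cross-coupling of the alkenyl triflate installs the methyl group and completes the vinylcyclopropane without touching a stereocentre.

Step 6
Reactants: 8 tert-butyldimethyl{[(1R,4S,6S)-2,5,5-trimethylbicyclo[4.1.0]hept-2-en-4-yl]oxy}silane
Product: 9 tert-butyldimethyl{[(1S,5S,7S)-2,6,6-trimethylbicyclo[3.2.0]hept-2-en-7-yl]oxy}silane
Conditions: hν (254 nm, quartz), p-xylene (triplet sensitiser), pentane, 20 °C, argon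
Reagents that add atoms: none
Why: Triplet energy transfer from p-xylene gives the alkene triplet of 8, whose C-2 radical is cyclopropylcarbinyl and opens the internal C-1–C-6 bond to a cyclohept-2-ene-1,4-diyl (allyl radical over C-1, C-2 and C-3, secondary radical at C-6) in which both cyclopropane stereocentres are erased, so the diastereomers of 8 converge. After intersystem crossing C-6 recombines with C-3, a net 1,3-shift (vinylcyclopropane-to-cyclopentene rearrangement); the closest known reaction is the sensitised rearrangement of 2-carene-type bicyclo[4.1.0]hept-2-enes to bicyclo[3.2.0]hept-2-enes. The one new bond closes two rings at once by transannular 1,4-diradical recombination: the cyclobutane, and the cyclopentene, which is the former cyclopropane enlarged by C-2 and C-3. The new centres C-1 and C-5 of 9 can only be cis, and their sense is relayed from the untouched carbinol carbon, because the bulky silyloxy group should take the exo face, away from the C-2 methyl group (allylic 1,2-strain) and the concave side; the endo diastereomer would later give the enantiomeric ketone and is removed here by chromatography. The step needs internal rather than external cyclopropane cleavage and closure rather than fragmentation of the diradical; the secondary C-6 radical (against a primary one) and the absence of a cis alkyl hydrogen for a homodienyl shift should secure this.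

Step 7
Reactants: 9 tert-butyldimethyl{[(1S,5S,7S)-2,6,6-trimethylbicyclo[3.2.0]hept-2-en-7-yl]oxy}silane
Product: 10 (1S,5S,7S)-2,6,6-trimethylbicyclo[3.2.0]hept-2-en-7-ol
Conditions: Bu4NF, THF, rt
Reagents that add atoms: none
Why: Fluoride cleavage of the silyl ether under non-acidic conditions leaves the strained alkene and all stereocentres untouched.

Step 8
Reactants: 10 (1S,5S,7S)-2,6,6-trimethylbicyclo[3.2.0]hept-2-en-7-ol
Product: 11 (1S,5S)-2,6,6-trimethylbicyclo[3.2.0]hept-2-en-7-one
Conditions: Dess–Martin periodinane, CH2Cl2, rt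
Reagents that add atoms: none
Why: Mild oxidation to the cyclobutanone removes the relay centre after it has fixed C-1 and C-5.

Step 9
Reactants: 12 2-(2-bromo-4-methoxyphenyl)acetic acid; 13 3-methoxyphenol
Product: 14 2-[4-methoxy-2-(3-methoxyphenoxy)phenyl]acetic acid
Conditions: CuI (10 mol%), N,N-dimethylglycine (30 mol%), Cs2CO3, 1,4-dioxane, 100 °C; then aq. HCl
Reagents that add atoms: none
Why: Ullmann diaryl ether coupling, assisted by the ortho carboxylate side chain, joins the two arenes; no stereocentre is formed.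

Step 10
Reactants: 14 2-[4-methoxy-2-(3-methoxyphenoxy)phenyl]acetic acid
Product: 15 3,7-dimethoxydibenzo[b,f]oxepin-10(11H)-one
Conditions: (CF3CO)2O, CF3CO2H, CH2Cl2, 0 °C to rt
Reagents that add atoms: none
Why: Intramolecular Friedel–Crafts acylation through the mixed anhydride closes the seven-membered ring para to the methoxy group of the phenoxy ring, the only unhindered activated position.

Step 11
Reactants: 15 3,7-dimethoxydibenzo[b,f]oxepin-10(11H)-one
Product: 16 2-bromo-3,7-dimethoxydibenzo[b,f]oxepin-10(11H)-one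
Conditions: NBS, MeCN, 0 °C
Reagents that add atoms: N-bromosuccinimide O=C1CCC(=O)N1Br
Why: Electrophilic aromatic bromination should go to the benzylic ring, ortho to methoxy and para to the ether oxygen, because the other ring is deactivated as a vinylogous ester of the ketone.

Step 12
Reactants: 16 2-bromo-3,7-dimethoxydibenzo[b,f]oxepin-10(11H)-one; 11 (1S,5S)-2,6,6-trimethylbicyclo[3.2.0]hept-2-en-7-one
Product: 18 2-bromo-11-[(1S,5S)-7-hydroxy-2,6,6-trimethylbicyclo[3.2.0]hept-2-en-7-yl]-3,7-dimethoxydibenzo[b,f]oxepin-10(11H)-one, via lithium enolate 17 (not isolated)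
Conditions: LiN(iPr)2, THF, −78 °C; then 11, −78 °C; aq. NH4Cl at −78 °C
Reagents that add atoms: lithium diisopropylamide CC(C)N([Li])C(C)C (lithium of 17)
Why: Aldol addition of the benzylic ketone enolate to the strained, electrophilic cyclobutanone; the two new centres (carbinol carbon and C-11) are formed without control and are both removed or reset in steps 13 and 14.

Step 13
Reactants: 18 2-bromo-11-[(1S,5S)-7-hydroxy-2,6,6-trimethylbicyclo[3.2.0]hept-2-en-7-yl]-3,7-dimethoxydibenzo[b,f]oxepin-10(11H)-one
Product: 19 2-bromo-3,7-dimethoxy-11-[(1S,5S)-2,6,6-trimethylbicyclo[3.2.0]hept-2-en-7-ylidene]dibenzo[b,f]oxepin-10(11H)-one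
Conditions: Burgess reagent, toluene, 60 °C
Reagents that add atoms: none
Why: Neutral syn-elimination of the tertiary β-hydroxy ketone (Burgess dehydration) towards the acidic α-hydrogen gives the conjugated alkylidenecyclobutane without retro-aldol cleavage.

Step 14
Reactants: 19 2-bromo-3,7-dimethoxy-11-[(1S,5S)-2,6,6-trimethylbicyclo[3.2.0]hept-2-en-7-ylidene]dibenzo[b,f]oxepin-10(11H)-one
Product: 20 2-bromo-3,7-dimethoxy-11-[(1R,5S,7S)-2,6,6-trimethylbicyclo[3.2.0]hept-2-en-7-yl]dibenzo[b,f]oxepin-10(11H)-one (C-11 epimers)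
Conditions: [(Ph3P)CuH]6, toluene, rt; aq. NH4Cl
Reagents that add atoms: none
Why: Copper hydride conjugate reduction delivers hydride to the cyclobutane carbon from the exo face, opposite the cyclopentene, which places the oxepinone substituent on the concave face cis to the ring-fusion bond; the C-11 centre is inconsequential.

Step 15
Reactants: 20 2-bromo-3,7-dimethoxy-11-[(1R,5S,7S)-2,6,6-trimethylbicyclo[3.2.0]hept-2-en-7-yl]dibenzo[b,f]oxepin-10(11H)-one
Product: 21 the pentacyclic enol ether that is the target with Br in place of the prenyl group and both phenols as methyl ethers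
Conditions: CF3SO3H (5 mol%), CH2Cl2, −20 to 0 °C
Reagents that add atoms: none
Why: Acid-catalysed cycloisomerisation of a δ,ε-unsaturated ketone to a 3,4-dihydro-2H-pyran: protonation of the trisubstituted alkene gives the tertiary cation, which the carbonyl oxygen on the concave face captures through a six-membered transition state (setting the tertiary ether centre cis to the cyclobutane), and loss of the α-proton gives the stilbene-like enol ether.

Step 16
Reactants: 21 the bromo dimethyl ether pentacycle
Product: 22 the bis(methyl ether) of the target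
Conditions: Bu3SnCH2CH=CMe2, Pd(PPh3)4 (5 mol%), DMF, 100 °C
Reagents that add atoms: tributyl(3-methylbut-2-en-1-yl)stannane CCCC[Sn](CCCC)(CCCC)CC=C(C)C
Why: Stille coupling of the aryl bromide with the prenylstannane, where reductive elimination at the less hindered allyl terminus should give the linear prenyl group; no stereocentre is affected.

Step 17
Reactants: 22 the bis(methyl ether) of the target
Product: 23 CNP0185814.1
Conditions: NaSEt, DMF, 130 °C; then aq. NH4Cl
Reagents that add atoms: none
Why: Nucleophilic demethylation of both aryl methyl ethers by thiolate under basic conditions spares the enol ether, the tertiary ether and the prenyl group.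

Compound list
1 | 4,4-dimethylcyclohexa-2,5-dien-1-one | O=C1C=CC(C)(C)C=C1 | starting material
2 | (S)-4,4-dimethyl-5-(4,4,5,5-tetramethyl-1,3,2-dioxaborolan-2-yl)cyclohex-2-en-1-one | O=C1C=CC(C)(C)[C@@H](B2OC(C)(C)C(C)(C)O2)C1 | intermediate
3 | (S)-5-hydroxy-4,4-dimethylcyclohex-2-en-1-one | O=C1C=CC(C)(C)[C@@H](O)C1 | intermediate
4 | (S)-5-[(tert-butyldimethylsilyl)oxy]-4,4-dimethylcyclohex-2-en-1-one | O=C1C=CC(C)(C)[C@@H](O[Si](C)(C)C(C)(C)C)C1 | intermediate
5 | (1R,4S,6S)-4-[(tert-butyldimethylsilyl)oxy]-5,5-dimethylbicyclo[4.1.0]heptan-2-one (cyclopropane anti to the silyloxy group) | O=C1C[C@H](O[Si](C)(C)C(C)(C)C)C(C)(C)[C@H]2C[C@@H]12 | intermediate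
6 | lithium (1R,4S,6S)-4-[(tert-butyldimethylsilyl)oxy]-5,5-dimethylbicyclo[4.1.0]hept-2-en-2-olate | [Li]OC1=C[C@H](O[Si](C)(C)C(C)(C)C)C(C)(C)[C@H]2C[C@@H]12 | intermediate
7 | (1R,4S,6S)-4-[(tert-butyldimethylsilyl)oxy]-5,5-dimethylbicyclo[4.1.0]hept-2-en-2-yl trifluoromethanesulfonate | O=S(=O)(OC1=C[C@H](O[Si](C)(C)C(C)(C)C)C(C)(C)[C@H]2C[C@@H]12)C(F)(F)F | intermediate
8 | tert-butyldimethyl{[(1R,4S,6S)-2,5,5-trimethylbicyclo[4.1.0]hept-2-en-4-yl]oxy}silane | CC1=C[C@H](O[Si](C)(C)C(C)(C)C)C(C)(C)[C@H]2C[C@@H]12 | intermediate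
9 | tert-butyldimethyl{[(1S,5S,7S)-2,6,6-trimethylbicyclo[3.2.0]hept-2-en-7-yl]oxy}silane (silyloxy exo, cis to H-1 and H-5) | CC(C)(C)[Si](C)(C)O[C@H]1[C@H]2[C@H](CC=C2C)C1(C)C | intermediate
10 | (1S,5S,7S)-2,6,6-trimethylbicyclo[3.2.0]hept-2-en-7-ol | O[C@H]1[C@H]2[C@H](CC=C2C)C1(C)C | intermediate
11 | (1S,5S)-2,6,6-trimethylbicyclo[3.2.0]hept-2-en-7-one | O=C1[C@H]2[C@H](CC=C2C)C1(C)C | intermediate
12 | 2-(2-bromo-4-methoxyphenyl)acetic acid | OC(=O)Cc1ccc(OC)cc1Br | starting material
13 | 3-methoxyphenol | COc1cccc(O)c1 | starting material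
14 | 2-[4-methoxy-2-(3-methoxyphenoxy)phenyl]acetic acid | OC(=O)Cc1ccc(OC)cc1Oc1cccc(OC)c1 | intermediate
15 | 3,7-dimethoxydibenzo[b,f]oxepin-10(11H)-one | O=C1Cc2ccc(OC)cc2Oc2cc(OC)ccc21 | intermediate
16 | 2-bromo-3,7-dimethoxydibenzo[b,f]oxepin-10(11H)-one | O=C1Cc2cc(Br)c(OC)cc2Oc2cc(OC)ccc21 | intermediate
17 | lithium 2-bromo-3,7-dimethoxydibenzo[b,f]oxepin-10-olate | [Li]OC1=Cc2cc(Br)c(OC)cc2Oc2cc(OC)ccc21 | intermediate
18 | 2-bromo-11-[(1S,5S)-7-hydroxy-2,6,6-trimethylbicyclo[3.2.0]hept-2-en-7-yl]-3,7-dimethoxydibenzo[b,f]oxepin-10(11H)-one (epimers at the carbinol carbon and C-11) | O=C1C(C3(O)[C@H]4[C@H](CC=C4C)C3(C)C)c2cc(Br)c(OC)cc2Oc2cc(OC)ccc21 | intermediate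
19 | 2-bromo-3,7-dimethoxy-11-[(1S,5S)-2,6,6-trimethylbicyclo[3.2.0]hept-2-en-7-ylidene]dibenzo[b,f]oxepin-10(11H)-one | O=C1C(=C3[C@H]4[C@H](CC=C4C)C3(C)C)c2cc(Br)c(OC)cc2Oc2cc(OC)ccc21 | intermediate
20 | 2-bromo-3,7-dimethoxy-11-[(1R,5S,7S)-2,6,6-trimethylbicyclo[3.2.0]hept-2-en-7-yl]dibenzo[b,f]oxepin-10(11H)-one (C-11 epimers; oxepinone on the concave face of the cyclobutane) | O=C1C([C@@H]3[C@H]4[C@H](CC=C4C)C3(C)C)c2cc(Br)c(OC)cc2Oc2cc(OC)ccc21 | intermediate
21 | target skeleton with Br in place of the prenyl group and both phenols as methyl ethers (three cyclobutane CH hydrogens all cis; ether oxygen on the tertiary carbon cis to the cyclobutane) | Brc1cc2c(cc1OC)Oc1cc(OC)ccc1C1=C2[C@@H]2[C@H]3[C@H](CC[C@@]3(C)O1)C2(C)C | intermediate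
22 | bis(methyl ether) of the target | CC(C)=CCc1cc2c(cc1OC)Oc1cc(OC)ccc1C1=C2[C@@H]2[C@H]3[C@H](CC[C@@]3(C)O1)C2(C)C | intermediate
23 | CNP0185814.1 | CC(C)=CCc1cc2c(cc1O)Oc1cc(O)ccc1C1=C2[C@@H]2[C@H]3[C@H](CC[C@@]3(C)O1)C2(C)C | target

Total step count: 17. Longest linear sequence: 14 steps (steps 1 to 8, then 12 to 17); the aromatic branch is steps 9 to 11.

Steps most likely to fail

Step 6. The triplet may cleave the external cyclopropane bond, the 1,4-diradical may fragment to an open-chain triene instead of closing, or closure may place the silyloxy group on the concave face. The fallback sets out from 5 and comes back at 9. It moves the rearrangement to the electron-rich silyl enol ether and runs it thermally. Ketone 5 is silylated (Me3SiOSO2CF3, NEt3) to (1R,4S,6S)-4-[(tert-butyldimethylsilyl)oxy]-5,5-dimethyl-2-[(trimethylsilyl)oxy]bicyclo[4.1.0]hept-2-ene F1. Flash vacuum pyrolysis at about 450 °C, the thermal cyclopentene annulation of 1-cyclopropyl silyl enol ethers, should give (1R,5S,7S)-7-[(tert-butyldimethylsilyl)oxy]-6,6-dimethyl-2-[(trimethylsilyl)oxy]bicyclo[3.2.0]hept-2-ene F2. MeLi followed by Comins' reagent converts it into (1R,5S,7S)-7-[(tert-butyldimethylsilyl)oxy]-6,6-dimethylbicyclo[3.2.0]hept-2-en-2-yl trifluoromethanesulfonate F3, and MeMgBr with Fe(acac)3 then gives 9.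

Step 12. Proton transfer from the hindered, enolisable cyclobutanone to the enolate, or retro-aldol reversal, may outrun C–C bond formation. The fallback sets out from 16 and comes back at 18. Ketone 16 is converted (Me3SiCl, NEt3, NaI, MeCN) into [(2-bromo-3,7-dimethoxydibenzo[b,f]oxepin-10-yl)oxy]trimethylsilane F4. A Mukaiyama aldol addition of this neutral silyl enol ether to 11, activated by TiCl4 in CH2Cl2 at −78 °C, should then give 18 without a basic enolate being present.

Step 15. Wagner–Meerwein ring expansion of the cyclobutane in the tertiary cyclobutylcarbinyl cation may compete with its capture by the carbonyl oxygen. The fallback sets out from 20 and comes back at 21 and avoids a free cation. Intramolecular alkoxymercuration with Hg(OCOCF3)2 in THF forms the mercurinium ion on the exo face, the carbonyl oxygen opens it anti at the tertiary carbon, and NaCl work-up gives the chloromercurio enol ether F5 (21 with HgCl on the ring CH2 next to the tertiary ether carbon, trans to the ether oxygen). NaBH4 in aqueous NaOH then replaces mercury by hydrogen to give 21.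

Further compounds
F1 | step 6 | (1R,4S,6S)-4-[(tert-butyldimethylsilyl)oxy]-5,5-dimethyl-2-[(trimethylsilyl)oxy]bicyclo[4.1.0]hept-2-ene | C[Si](C)(C)OC1=C[C@H](O[Si](C)(C)C(C)(C)C)C(C)(C)[C@H]2C[C@@H]12
F2 | step 6 | (1R,5S,7S)-7-[(tert-butyldimethylsilyl)oxy]-6,6-dimethyl-2-[(trimethylsilyl)oxy]bicyclo[3.2.0]hept-2-ene | CC(C)(C)[Si](C)(C)O[C@H]1[C@H]2[C@H](CC=C2O[Si](C)(C)C)C1(C)C
F3 | step 6 | (1R,5S,7S)-7-[(tert-butyldimethylsilyl)oxy]-6,6-dimethylbicyclo[3.2.0]hept-2-en-2-yl trifluoromethanesulfonate | CC(C)(C)[Si](C)(C)O[C@H]1[C@H]2[C@H](CC=C2OS(=O)(=O)C(F)(F)F)C1(C)C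
F4 | step 12 | [(2-bromo-3,7-dimethoxydibenzo[b,f]oxepin-10-yl)oxy]trimethylsilane | C[Si](C)(C)OC1=Cc2cc(Br)c(OC)cc2Oc2cc(OC)ccc21
F5 | step 15 | chloromercurio derivative of 21 (HgCl on the ring CH2 next to the tertiary ether carbon, trans to the ether oxygen) | Brc1cc2c(cc1OC)Oc1cc(OC)ccc1C1=C2[C@@H]2[C@H]3[C@H](C[C@H]([Hg]Cl)[C@@]3(C)O1)C2(C)C
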